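Thymol numbering is used: C7 benzylic CH2O, C8 quaternary oxirane carbon, C9 oxirane CH2, C10 acyloxymethyl carbon.
Retrosynthesis cuts, in this order: the aryl angelate C–O bond, the two (R)-2-methylbutanoate C–O bonds at C7 and C10, the oxirane bonds C8–C9 and C9–O, and last the aryl–C8 bond.
Enabling feature: the oxirane has a quaternary C8 bound to the arene, the ring oxygen, the ring methylene C9 and C10H2O, so C9 can be delivered as a one-carbon sulfur ylide to a C8 aryl ketone.
Forward: a bought benzene ring is allylated, reduced and silylated; its aryllithium is acylated by a silylated glycolic Weinreb amide (aryl–C8); methylene transfer closes the only new ring, the oxirane; desilylation, double acylation and allyl-to-angeloyl exchange at the phenol finish the molecule.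
Stereochemistry: C8 comes from catalyst-controlled enantiofacial methylene transfer under LaLi3[(R)-1,1'-bi-2-naphtholate]3; both acyl stereocentres are bought as (R)-2-methylbutanoic acid and the Z alkene as angelic acid, and neither is touched afterwards.

Key step: step 8

Assumption: the catalyst built from (R)-binaphthol is taken to be the enantiomer that transfers CH2 to the ketone face leading to the required C8 configuration; the sense is to be confirmed on the first run, and the (S)-binaphthol catalyst is substituted with nothing else changed if it is opposite.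
Remark on descriptors: one and the same spatial arrangement at C8 reads R in the bis-silyl ether, the diester, the phenol and the target, and S in the betaine and the diol, because the CIP rank of C10 against C9 changes with the group on O10.
Remark on handling: from step 8 onwards the tertiary benzylic oxirane is acid-labile, so work-ups stay neutral to basic and chromatography uses triethylamine-deactivated silica.

Step 1
Reactants: 1 methyl 4-bromo-3-hydroxybenzoate
Product: 2 methyl 3-(allyloxy)-4-bromobenzoate
Conditions: allyl bromide, K2CO3, DMF, rt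
Reagents that add atoms: allyl bromide, C=CCBr
Why: Williamson ether synthesis, in which the carbonate-generated phenoxide displaces bromide from the allylic halide by SN2 while the methyl ester is untouched at room temperature.

Step 2
Reactants: 2 methyl 3-(allyloxy)-4-bromobenzoate
Product: 3 [3-(allyloxy)-4-bromophenyl]methanol
Conditions: i-Bu2AlH (2.5 equiv), CH2Cl2, −78 to 0 °C; aq. KNaC4H4O6 work-up
Reagents that add atoms: none
Why: Aluminium hydride reduction of an ester, in which two hydride equivalents take the benzoate to the benzylic alcohol below 0 °C without touching the aryl bromide or the terminal alkene of the allyl ether.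

Step 3
Reactants: 3 [3-(allyloxy)-4-bromophenyl]methanol
Product: 4 {[3-(allyloxy)-4-bromobenzyl]oxy}(tert-butyl)dimethylsilane
Conditions: TBSCl, imidazole, DMF, rt
Reagents that add atoms: tert-butyldimethylsilyl chloride, CC(C)(C)[Si](C)(C)Cl
Why: Imidazole-promoted silylation of a primary alcohol gives a silyl ether that tolerates the organolithium, ylide and lanthanum chemistry that follows.

Step 4
Reactants: 5 methyl glycolate
Product: 6 methyl {[tert-butyl(dimethyl)silyl]oxy}acetate
Conditions: TBSCl, imidazole, CH2Cl2, 0 °C to rt
Reagents that add atoms: tert-butyldimethylsilyl chloride, CC(C)(C)[Si](C)(C)Cl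
Why: The same imidazole-promoted silylation masks the glycolate hydroxyl, which must be non-acidic and a poor donor in steps 5, 6 and 8.

Step 5
Reactants: 6 methyl {[tert-butyl(dimethyl)silyl]oxy}acetate
Product: 7 2-{[tert-butyl(dimethyl)silyl]oxy}-N-methoxy-N-methylacetamide
Conditions: MeNH(OMe)·HCl, i-PrMgCl, THF, −20 to 0 °C
Reagents that add atoms: N,O-dimethylhydroxylamine hydrochloride, CNOC.Cl
Why: Weinreb amide synthesis from an ester, in which the chloromagnesium amide of the hydroxylamine adds to the ester faster than the Grignard reagent does and the amide formed resists further addition at this temperature.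

Step 6
Reactants: 4 {[3-(allyloxy)-4-bromobenzyl]oxy}(tert-butyl)dimethylsilane; 7 2-{[tert-butyl(dimethyl)silyl]oxy}-N-methoxy-N-methylacetamide
Product: 10 1-[2-(allyloxy)-4-({[tert-butyl(dimethyl)silyl]oxy}methyl)phenyl]-2-{[tert-butyl(dimethyl)silyl]oxy}ethan-1-one, via aryllithium 8 (not isolated), via lithium hemiaminal alkoxide 9 (not isolated)
Conditions: n-BuLi, THF, −78 °C; then 7, −78 to −40 °C; aq. NH4Cl
Reagents that add atoms: none
Why: Bromine–lithium exchange followed by Weinreb ketone synthesis, in which exchange at −78 °C outruns any attack on the allyl ether, aryllithium 8 adds once to amide 7, and the five-membered lithium chelate 9 survives until aqueous work-up so that no tertiary alcohol forms.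

Step 7
Reactants: 11 trimethylsulfoxonium iodide
Product: 12 dimethyloxosulfonium methylide
Conditions: NaH, THF, reflux; filtered under argon, titrated, used as THF solution
Reagents that add atoms: none
Why: Corey–Chaykovsky ylide formation, in which irreversible deprotonation of the sulfoxonium salt by NaH with loss of dihydrogen gives a THF solution of the stabilised ylide that can be dosed accurately.

Step 8
Reactants: 10 1-[2-(allyloxy)-4-({[tert-butyl(dimethyl)silyl]oxy}methyl)phenyl]-2-{[tert-butyl(dimethyl)silyl]oxy}ethan-1-one; 12 dimethyloxosulfonium methylide (1.2 equiv, added slowly)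
Product: 14 (R)-2-[2-(allyloxy)-4-({[tert-butyl(dimethyl)silyl]oxy}methyl)phenyl]-2-({[tert-butyl(dimethyl)silyl]oxy}methyl)oxirane, via sulfoxonium betaine 13 (not isolated)
Conditions: LaLi3[(R)-1,1'-bi-2-naphtholate]3 (5–10 mol %), tris(2,4,6-trimethoxyphenyl)phosphine oxide (5–10 mol %), 5 Å MS, THF, rt
Reagents that add atoms: none
Why: The trivalent lanthanum centre of the binaphtholate binds the C8 carbonyl while a lithium binaphtholate oxygen holds ylide 12, whose carbon adds to one carbonyl face to form C8–C9 and betaine 13. The C8 alkoxide of 13 then displaces dimethyl sulfoxide from C9 in a 3-exo-tet closure that forms C9–O and the oxirane, the only ring made in the route. The closest known reaction type is the catalytic asymmetric Corey–Chaykovsky epoxidation of aryl methyl ketones with LnM3(binaphtholate)3 catalysts (Ln a rare earth, M an alkali metal) and a triarylphosphine oxide additive, and 10 belongs to the same class of aryl alkyl ketones. The C8 stereocentre is set by the catalyst alone, the binaphtholate pocket placing the ortho-allyloxy aryl group and the CH2OSi arm in different quadrants, since 10 has no stereocentre of its own. The step needs enantiofacial selectivity and addition in preference to enolisation or to further ring expansion to an oxetane; these should be secured by the large size difference between the two ketone substituents, the poor donor ability of the silyl ether oxygen (no competing chelation), the low basicity of the sulfoxonium ylide and the use of a small excess of 12 at room temperature.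

Step 9
Reactants: 14 (R)-2-[2-(allyloxy)-4-({[tert-butyl(dimethyl)silyl]oxy}methyl)phenyl]-2-({[tert-butyl(dimethyl)silyl]oxy}methyl)oxirane
Product: 15 {(S)-2-[2-(allyloxy)-4-(hydroxymethyl)phenyl]oxiran-2-yl}methanol
Conditions: Bu4NF (2.2 equiv), THF, 0 °C
Reagents that add atoms: none
Why: Fluoride-driven cleavage of both primary silyl ethers should proceed at 0 °C without touching the oxirane or the allyl ether, and a Payne shift of the C10 alkoxide would be degenerate in this 2,2-disubstituted glycidol, so the C8 configuration cannot be eroded.

Step 10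
Reactants: 16 (R)-2-methylbutanoic acid (2 equiv)
Product: 17 (R)-2-methylbutanoic anhydride
Conditions: DCC (0.5 equiv per acid), CH2Cl2, 0 °C to rt; filtration of the urea
Reagents that add atoms: (R)-2-methylbutanoic acid (second molecule of 16), CC[C@@H](C)C(=O)O
Why: Carbodiimide dehydration, in which one molecule of the acid is activated as its O-acylisourea and acylated by the carboxylate of a second molecule, joins two acid units into the symmetric anhydride under base-free conditions that leave the α-stereocentre untouched.

Step 11
Reactants: 15 {(S)-2-[2-(allyloxy)-4-(hydroxymethyl)phenyl]oxiran-2-yl}methanol; 17 (R)-2-methylbutanoic anhydride (2.5 equiv, one acyl group taken from each of two molecules)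
Product: 18 {(R)-2-[2-(allyloxy)-4-({[(R)-2-methylbutanoyl]oxy}methyl)phenyl]oxiran-2-yl}methyl (R)-2-methylbutanoate
Conditions: Et3N, DMAP (cat.), CH2Cl2, 0 °C to rt
Reagents that add atoms: none
Why: DMAP-catalysed acyl transfer from the anhydride (Steglich-type acylation) esterifies both primary hydroxyls under basic conditions, so the acid-labile oxirane never meets a free carboxylic acid, and the acyl α-stereocentres are carried over because acyl transfer is faster than α-deprotonation of the activated acyl group.

Step 12
Reactants: 19 angelic acid (2 equiv)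
Product: 20 angelic anhydride
Conditions: DCC (0.5 equiv per acid), CH2Cl2, 0 °C to rt; filtration of the urea
Reagents that add atoms: angelic acid (second molecule of 19), C/C=C(/C)C(=O)O
Why: The same carbodiimide dehydration couples two molecules of the acid through the O-acylisourea of one of them and gives the symmetric anhydride without base, nucleophilic catalyst or heat, conditions under which the Z double bond should not isomerise to the tiglate.

Step 13
Reactants: 18 {(R)-2-[2-(allyloxy)-4-({[(R)-2-methylbutanoyl]oxy}methyl)phenyl]oxiran-2-yl}methyl (R)-2-methylbutanoate; 20 angelic anhydride (2 equiv)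
Product: 22 {(R)-2-[2-{[(Z)-2-methylbut-2-enoyl]oxy}-4-({[(R)-2-methylbutanoyl]oxy}methyl)phenyl]oxiran-2-yl}methyl (R)-2-methylbutanoate (CNP0166772.1), via phenol 21 (not isolated)
Conditions: Pd(PPh3)4 (5 mol %), morpholine (1.1 equiv), THF, rt; then 20, Et3N, DMAP (cat.), 0 °C
Reagents that add atoms: none
Why: Tsuji–Trost deallylation followed by phenol acylation, in which zerovalent palladium ionises the aryl allyl ether, morpholine captures the allyl fragment, and phenol 21 is acylated in the same flask by anhydride 20 at 0 °C before it can open the neighbouring oxirane, the fast acyl transfer to the phenol keeping the angelate Z.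

Compound list
1 | methyl 4-bromo-3-hydroxybenzoate | COC(=O)c1ccc(Br)c(O)c1 | starting material
2 | methyl 3-(allyloxy)-4-bromobenzoate | COC(=O)c1ccc(Br)c(OCC=C)c1 | intermediate
3 | [3-(allyloxy)-4-bromophenyl]methanol | OCc1ccc(Br)c(OCC=C)c1 | intermediate
4 | {[3-(allyloxy)-4-bromobenzyl]oxy}(tert-butyl)dimethylsilane | C=CCOc1cc(CO[Si](C)(C)C(C)(C)C)ccc1Br | intermediate
5 | methyl glycolate | COC(=O)CO | starting material
6 | methyl {[tert-butyl(dimethyl)silyl]oxy}acetate | COC(=O)CO[Si](C)(C)C(C)(C)C | intermediate
7 | 2-{[tert-butyl(dimethyl)silyl]oxy}-N-methoxy-N-methylacetamide | CON(C)C(=O)CO[Si](C)(C)C(C)(C)C | intermediate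
8 | [2-(allyloxy)-4-({[tert-butyl(dimethyl)silyl]oxy}methyl)phenyl]lithium (not isolated) | [Li]c1ccc(CO[Si](C)(C)C(C)(C)C)cc1OCC=C | intermediate
9 | lithium 1-[2-(allyloxy)-4-({[tert-butyl(dimethyl)silyl]oxy}methyl)phenyl]-2-{[tert-butyl(dimethyl)silyl]oxy}-1-[methoxy(methyl)amino]ethan-1-olate (racemic tetrahedral adduct, not isolated) | [Li+].[O-]C(CO[Si](C)(C)C(C)(C)C)(N(C)OC)c1ccc(CO[Si](C)(C)C(C)(C)C)cc1OCC=C | intermediate
10 | 1-[2-(allyloxy)-4-({[tert-butyl(dimethyl)silyl]oxy}methyl)phenyl]-2-{[tert-butyl(dimethyl)silyl]oxy}ethan-1-one | C=CCOc1cc(CO[Si](C)(C)C(C)(C)C)ccc1C(=O)CO[Si](C)(C)C(C)(C)C | intermediate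
11 | trimethylsulfoxonium iodide | C[S+](C)(C)=O.[I-] | starting material
12 | dimethyloxosulfonium methylide (THF solution) | C[S+](C)(=O)[CH2-] | intermediate
13 | (S)-2-[2-(allyloxy)-4-({[tert-butyl(dimethyl)silyl]oxy}methyl)phenyl]-3-{[tert-butyl(dimethyl)silyl]oxy}-1-(dimethyloxosulfonio)propan-2-olate (betaine, not isolated) | C=CCOc1cc(CO[Si](C)(C)C(C)(C)C)ccc1[C@]([O-])(CO[Si](C)(C)C(C)(C)C)C[S+](C)(C)=O | intermediate
14 | (R)-2-[2-(allyloxy)-4-({[tert-butyl(dimethyl)silyl]oxy}methyl)phenyl]-2-({[tert-butyl(dimethyl)silyl]oxy}methyl)oxirane | C=CCOc1cc(CO[Si](C)(C)C(C)(C)C)ccc1[C@]1(CO[Si](C)(C)C(C)(C)C)CO1 | intermediate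
15 | {(S)-2-[2-(allyloxy)-4-(hydroxymethyl)phenyl]oxiran-2-yl}methanol | C=CCOc1cc(CO)ccc1[C@]1(CO)CO1 | intermediate
16 | (R)-2-methylbutanoic acid | CC[C@@H](C)C(=O)O | starting material
17 | (R)-2-methylbutanoic anhydride | CC[C@@H](C)C(=O)OC(=O)[C@H](C)CC | intermediate
18 | {(R)-2-[2-(allyloxy)-4-({[(R)-2-methylbutanoyl]oxy}methyl)phenyl]oxiran-2-yl}methyl (R)-2-methylbutanoate | C=CCOc1cc(COC(=O)[C@H](C)CC)ccc1[C@]1(COC(=O)[C@H](C)CC)CO1 | intermediate
19 | angelic acid, (Z)-2-methylbut-2-enoic acid | C/C=C(/C)C(=O)O | starting material
20 | angelic anhydride, (Z)-2-methylbut-2-enoic anhydride | C/C=C(/C)C(=O)OC(=O)/C(C)=C\C | intermediate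
21 | {(R)-2-[2-hydroxy-4-({[(R)-2-methylbutanoyl]oxy}methyl)phenyl]oxiran-2-yl}methyl (R)-2-methylbutanoate (not isolated) | Oc1cc(COC(=O)[C@H](C)CC)ccc1[C@]1(COC(=O)[C@H](C)CC)CO1 | intermediate
22 | {(R)-2-[2-{[(Z)-2-methylbut-2-enoyl]oxy}-4-({[(R)-2-methylbutanoyl]oxy}methyl)phenyl]oxiran-2-yl}methyl (R)-2-methylbutanoate, CNP0166772.1 | C/C=C(/C)C(=O)Oc1cc(COC(=O)[C@H](C)CC)ccc1[C@]1(COC(=O)[C@H](C)CC)CO1 | target

Total step count: 13.
Longest linear sequence: 8 steps (steps 1, 2, 3, 6, 8, 9, 11 and 13, from 1 to 22).

Steps most likely to fail

Step 8. Facial discrimination may be insufficient, because the CH2OSi arm is bulkier than the methyl group for which this catalyst type works best, and the ylide may enolise the α-silyloxy ketone instead of adding to it. The fallback sets out from 10 and comes back to the route at 15. Wittig methylenation of 10 (Ph3PCH3Br, KOt-Bu, THF, 0 °C to rt) should give tert-butyl{[3-(allyloxy)-4-(3-{[tert-butyl(dimethyl)silyl]oxy}prop-1-en-2-yl)benzyl]oxy}dimethylsilane F1. Bu4NF in THF then removes both silyl groups to give 2-[2-(allyloxy)-4-(hydroxymethyl)phenyl]prop-2-en-1-ol F2. Sharpless asymmetric epoxidation of F2 (Ti(Oi-Pr)4 and L-(+)-diisopropyl tartrate in stoichiometric amount because two hydroxyls bind titanium, t-BuOOH, 4 Å MS, CH2Cl2, −20 °C) uses the C10 hydroxyl to direct oxygen transfer to the alkene face fixed by the tartrate. This is the face that gives (S)-glycidol from allyl alcohol and corresponds here to the S descriptor of diol 15, which should form directly. The allyl ether alkene has no allylic hydroxyl and is left alone. The route continues with step 11.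

Step 13. The phenol set free next to the oxirane may attack C9 (closure to a 3-hydroxy-2,3-dihydrobenzofuran) or open the C8–O bond through an ortho-quinone-methide pathway before it is acylated, and the angelate may drift to the E isomer in the presence of amine and DMAP. The fallback sets out from 18 and comes back at 22. Hydrostannolytic allyl cleavage (Pd(PPh3)4, Bu3SnH, CH2Cl2, rt) converts 18, with loss of propene, into the covalent tin phenoxide tributyl{2-[(R)-2-({[(R)-2-methylbutanoyl]oxy}methyl)oxiran-2-yl]-5-({[(R)-2-methylbutanoyl]oxy}methyl)phenoxy}stannane F3. This species is far less nucleophilic than a phenoxide and is acylated in the same flask by anhydride 20 without amine base, so that no free phenol is present at any time.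

Step 6. The aryllithium may be quenched by proton transfer from the α-CH2 of amide 7, or acylation may be slow enough for 8 to add to its own allyl group on warming, returning debrominated or cyclised arene. The fallback sets out from 4 and comes back at 10. Aryllithium 8 is generated as before and trapped at −78 °C with the far more electrophilic, commercially available (tert-butyldimethylsilyloxy)acetaldehyde to give 1-[2-(allyloxy)-4-({[tert-butyl(dimethyl)silyl]oxy}methyl)phenyl]-2-{[tert-butyl(dimethyl)silyl]oxy}ethan-1-ol F4. Dess–Martin periodinane (NaHCO3, CH2Cl2, rt) then oxidises F4 to ketone 10.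

Further compounds
F1 | step 8 | tert-butyl{[3-(allyloxy)-4-(3-{[tert-butyl(dimethyl)silyl]oxy}prop-1-en-2-yl)benzyl]oxy}dimethylsilane | C=CCOc1cc(CO[Si](C)(C)C(C)(C)C)ccc1C(=C)CO[Si](C)(C)C(C)(C)C
F2 | step 8 | 2-[2-(allyloxy)-4-(hydroxymethyl)phenyl]prop-2-en-1-ol | C=CCOc1cc(CO)ccc1C(=C)CO
F3 | step 13 | tributyl{2-[(R)-2-({[(R)-2-methylbutanoyl]oxy}methyl)oxiran-2-yl]-5-({[(R)-2-methylbutanoyl]oxy}methyl)phenoxy}stannane | CCCC[Sn](CCCC)(CCCC)Oc1cc(COC(=O)[C@H](C)CC)ccc1[C@]1(COC(=O)[C@H](C)CC)CO1
F4 | step 6 | 1-[2-(allyloxy)-4-({[tert-butyl(dimethyl)silyl]oxy}methyl)phenyl]-2-{[tert-butyl(dimethyl)silyl]oxy}ethan-1-ol (racemic) | C=CCOc1cc(CO[Si](C)(C)C(C)(C)C)ccc1C(O)CO[Si](C)(C)C(C)(C)C
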